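**Retrosynthetic overview**
1. The central C12–C12′ bond is made last, by crossed Kolbe electrolysis of two bicyclic acetic acids: 17 (exo-methylene, free 3-OH) and 19 (3,10-diacetate).
2. Both acids come from one keto acid 16: Wittig methylenation gives 17, MeMgBr addition with in-situ acetylation gives 19.
3. The oxepane (second ring of each half) is closed at C7–O–C2 by a new acetoxonium etherification of triol ester 13.
4. The cyclohexanone (first ring) is carved out of (−)-verbenone: Cu-catalysed conjugate addition/allylation sets C6, cyclobutane fragmentation and ozonolysis–Criegee turn the bridge carbon into C7–O and the allyl group into CH2CO2Me.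
5. The C2–C5 arm with the C3 carbinol comes from (S)-α-hydroxy-γ-butyrolactone, as acetonide iodide 4.

Assumption: (3S)-3-hydroxyoxolan-2-one (made from L-malic acid) and (1S,5S)-(−)-verbenone (from (−)-α-pinene) are bought as such. Locants in the notes follow the squalene-type chain of each half: C2 = CMe2, C3 = CH–O, C6 = quaternary C–Me, C7 = ring CH–O, C10 = carbon bearing =CH2 or Me/OAc, C11 = ring CH, C12 = bridge CH2, C13 = carboxyl carbon.

Step 1
Reactants: 1 (3S)-3-hydroxyoxolan-2-one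
Product: 2 (3S)-4-methylpentane-1,3,4-triol
Conditions: MeMgBr (3.5 equiv), THF, 0 °C → rt; aq. NH4Cl
Reagents that add atoms: methylmagnesium bromide, C[Mg]Br
Why: Double Grignard addition to the lactone carbonyl (the first equivalent only deprotonates the α-OH) gives the tertiary carbinol, and the purchased (S) centre, the future C3, is not touched.

Step 2
Reactants: 2 (3S)-4-methylpentane-1,3,4-triol
Product: 3 2-[(4S)-2,2,5,5-tetramethyl-1,3-dioxolan-4-yl]ethan-1-ol
Conditions: Me2C(OMe)2, acetone, PPTS (cat.), rt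
Reagents that add atoms: 2,2-dimethoxypropane, COC(C)(C)OC
Why: Thermodynamic acetalisation closes the five-membered dioxolane on the vicinal secondary/tertiary diol in preference to the 1,3-dioxane, leaving the primary OH free.

Step 3
Reactants: 3 2-[(4S)-2,2,5,5-tetramethyl-1,3-dioxolan-4-yl]ethan-1-ol
Product: 4 (4S)-4-(2-iodoethyl)-2,2,5,5-tetramethyl-1,3-dioxolane
Conditions: I2, PPh3, imidazole, CH2Cl2, 0 °C → rt
Reagents that add atoms: iodine, II
Why: Appel iodination is an SN2 displacement at the primary carbon, remote from the stereocentre.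

Step 4
Reactants: 4 (4S)-4-(2-iodoethyl)-2,2,5,5-tetramethyl-1,3-dioxolane; 5 (1S,5S)-4,6,6-trimethylbicyclo[3.1.1]hept-3-en-2-one [(−)-verbenone]
Product: 8 (1S,3R,4R,5R)-4,6,6-trimethyl-3-(prop-2-en-1-yl)-4-{2-[(4S)-2,2,5,5-tetramethyl-1,3-dioxolan-4-yl]ethyl}bicyclo[3.1.1]heptan-2-one, via Grignard reagent 6 (not isolated), via magnesium enolate 7 (not isolated)
Conditions: 4, Mg, THF, rt; then CuBr·SMe2 (15 mol %), 5, THF, −40 → 0 °C; then allyl bromide, HMPA, −20 °C → rt
Reagents that add atoms: allyl bromide, C=CCBr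
Why: Copper-catalysed 1,4-addition to the strained enone occurs only on the face anti to the gem-dimethyl bridge, which sets the quaternary carbon (future C6) with the chain trans and the methyl cis to the bridge carbon that becomes the C7 oxygen; the enolate, which can only lie towards C3 because C1 is a bridgehead, is then C-allylated anti to the bridge (this future C11 centre is epimerisable and is corrected in steps 6 and 9).

Step 5
Reactants: 8 (1S,3R,4R,5R)-4,6,6-trimethyl-3-(prop-2-en-1-yl)-4-{2-[(4S)-2,2,5,5-tetramethyl-1,3-dioxolan-4-yl]ethyl}bicyclo[3.1.1]heptan-2-one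
Product: 9 (4R,5R,6R)-5-[(3S)-3,4-bis(acetyloxy)-4-methylpentyl]-5-methyl-4-(prop-1-en-2-yl)-6-(prop-2-en-1-yl)cyclohex-1-en-1-yl acetate
Conditions: BF3·OEt2, Zn(OAc)2, Ac2O, 0 °C → rt
Reagents that add atoms: acetic anhydride, CC(=O)OC(C)=O
Why: Lewis-acid push–pull fragmentation of the cyclobutane cleaves the C1–C6 bond of the verbanone to an enol acetate and a tertiary cation that loses a proton to the isopropenyl group; the bridgehead (future C7) and the quaternary carbon keep their configuration, and the acetonide is acetolysed to the diacetate without breaking the C3–O bond.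

Step 6
Reactants: 9 (4R,5R,6R)-5-[(3S)-3,4-bis(acetyloxy)-4-methylpentyl]-5-methyl-4-(prop-1-en-2-yl)-6-(prop-2-en-1-yl)cyclohex-1-en-1-yl acetate
Product: 10 (2S,3R,4R)-3-[(3S)-3,4-dihydroxy-4-methylpentyl]-3-methyl-4-(prop-1-en-2-yl)-2-(prop-2-en-1-yl)cyclohexan-1-one
Conditions: NaOMe, MeOH, 40 °C
Reagents that add atoms: none
Why: Zemplén methanolysis removes the enol and alkyl acetates, and the α-centre of the freed ketone (C11) equilibrates towards the equatorial allyl epimer, cis to the quaternary methyl.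

Step 7
Reactants: 10 (2S,3R,4R)-3-[(3S)-3,4-dihydroxy-4-methylpentyl]-3-methyl-4-(prop-1-en-2-yl)-2-(prop-2-en-1-yl)cyclohexan-1-one
Product: 13 methyl [(1S,2S,3S)-2-[(3S)-3,4-dihydroxy-4-methylpentyl]-3-hydroxy-2-methyl-6-oxocyclohexyl]acetate, via bis(methoxy hydroperoxide) 11 (not isolated), via keto ester diacetate 12 (not isolated)
Conditions: O3, CH2Cl2/MeOH, NaHCO3, −78 °C; then Ac2O, Et3N, DMAP, 0 → 40 °C; then NaOMe, MeOH, 40 °C
Reagents that add atoms: ozone, [O-][O+]=O; methanol, CO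
Why: Ozonolysis in methanol gives two α-methoxy hydroperoxides; on acylation the one from the allyl group is dehydrated to the methyl ester, and the one from the isopropenyl group undergoes Criegee rearrangement, the ring carbon migrating to oxygen with retention so that C7 carries OAc; methanolysis then frees the hydroxyls.

Step 8
Reactants: 13 methyl [(1S,2S,3S)-2-[(3S)-3,4-dihydroxy-4-methylpentyl]-3-hydroxy-2-methyl-6-oxocyclohexyl]acetate
Product: 15 methyl [(3S,5aS,6S,9aS)-3-(acetyloxy)-2,2,5a-trimethyl-7-oxodecahydro-1-benzoxepin-6-yl]acetate, via cyclic orthoacetate 14 (not isolated)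
Conditions: MeC(OMe)3, PPTS (cat.), CH2Cl2, rt; evaporate; then BF3·OEt2 (cat.), CH2Cl2, −40 → 0 °C
Reagents that add atoms: trimethyl orthoacetate, COC(C)(OC)OC
Why: Proposed new method: BF3 ionises the cyclic orthoacetate of the 2,3-diol to a 1,3-dioxolan-2-ylium (acetoxonium) ion, which the C7 hydroxyl opens at the tertiary carbon C2 (SN1-like; SN2 at C3 is neopentyl-blocked) to close the trans-fused oxepane, so the C3–O bond is never broken and C3 emerges as the (S)-acetate; the closest known reactions are the orthoester/BF3 cyclisation of 1,2,n-triols to tetrahydrofurans and tetrahydropyrans and the acid-promoted opening of trisubstituted epoxides at the tertiary carbon, and what is new is the seven-membered ring and attack at a fully substituted acetoxonium carbon.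

Step 9
Reactants: 15 methyl [(3S,5aS,6S,9aS)-3-(acetyloxy)-2,2,5a-trimethyl-7-oxodecahydro-1-benzoxepin-6-yl]acetate
Product: 16 [(3S,5aS,6S,9aS)-3-hydroxy-2,2,5a-trimethyl-7-oxodecahydro-1-benzoxepin-6-yl]acetic acid
Conditions: LiOH, THF/MeOH/H2O, 40 °C; then aq. HCl (pH 3)
Reagents that add atoms: lithium hydroxide, [Li+].[OH-]
Why: Saponification cleaves the methyl ester and the C3 acetate, and in the now rigid trans-fused bicycle the base equilibrates the ketone α-centre C11 to the equatorial side chain (cis to the axial angular methyl).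

Step 10
Reactants: 16 [(3S,5aS,6S,9aS)-3-hydroxy-2,2,5a-trimethyl-7-oxodecahydro-1-benzoxepin-6-yl]acetic acid
Product: 17 [(3S,5aS,6R,9aS)-3-hydroxy-2,2,5a-trimethyl-7-methylidenedecahydro-1-benzoxepin-6-yl]acetic acid
Conditions: Ph3PCH3Br, KOtBu (6 equiv each), THF/toluene, 0 → 70 °C; aq. citric acid
Reagents that add atoms: methyltriphenylphosphonium bromide, C[P+](c1ccccc1)(c1ccccc1)c1ccccc1.[Br-]
Why: Wittig methylenation with excess ylide tolerates the carboxylate and alkoxide and turns the C10 ketone into the exocyclic alkene, with C11 kept as the thermodynamic equatorial epimer.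

Step 11
Reactants: 16 [(3S,5aS,6S,9aS)-3-hydroxy-2,2,5a-trimethyl-7-oxodecahydro-1-benzoxepin-6-yl]acetic acid
Product: 19 [(3S,5aS,6S,7R,9aS)-3,7-bis(acetyloxy)-2,2,5a,7-tetramethyldecahydro-1-benzoxepin-6-yl]acetic acid, via bromomagnesium alkoxide 18 (not isolated)
Conditions: MeMgBr (6 equiv), CeCl3, THF, −78 → 0 °C; then Ac2O, DMAP (cat.), 0 °C → rt; aq. NaHCO3, then citric acid
Reagents that add atoms: methylmagnesium bromide, C[Mg]Br; acetic anhydride, CC(=O)OC(C)=O
Why: Grignard addition to the C10 ketone is equatorial, away from the 1,3-diaxial angular methyl, giving the axial tertiary alkoxide (7R); both magnesium alkoxides are then O-acylated in the flask before lactonisation can occur, and the mixed anhydride of the carboxylate is hydrolysed on work-up.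

Step 12
Reactants: 17 [(3S,5aS,6R,9aS)-3-hydroxy-2,2,5a-trimethyl-7-methylidenedecahydro-1-benzoxepin-6-yl]acetic acid; 19 [(3S,5aS,6S,7R,9aS)-3,7-bis(acetyloxy)-2,2,5a,7-tetramethyldecahydro-1-benzoxepin-6-yl]acetic acid
Product: 20 (3S,5aS,6R,9aS)-6-{2-[(3S,5aS,6S,7R,9aS)-3,7-bis(acetyloxy)-2,2,5a,7-tetramethyldecahydro-1-benzoxepin-6-yl]ethyl}-2,2,5a-trimethyl-7-methylidenedecahydro-1-benzoxepin-3-ol (CNP0412606.1)
Conditions: 17 (1 equiv), 19 (3 equiv), KOH (10 mol % of acid), MeOH, Pt anode/Pt cathode, undivided cell, 0.25 A cm⁻², 20 °C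
Reagents that add atoms: none
Why: Crossed Kolbe electrolysis decarboxylates both carboxylates at the anode to primary radicals whose cross-combination forms the C12–C12′ bond; no stereocentre is involved and the excess of 19 raises the yield on 17.

**Compound list**
1 | (3S)-3-hydroxyoxolan-2-one [(S)-α-hydroxy-γ-butyrolactone] | O[C@H]1CCOC1=O | starting material
2 | (3S)-4-methylpentane-1,3,4-triol | OCC[C@H](O)C(C)(C)O | intermediate
3 | 2-[(4S)-2,2,5,5-tetramethyl-1,3-dioxolan-4-yl]ethan-1-ol | OCC[C@H]1C(C)(C)OC(C)(C)O1 | intermediate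
4 | (4S)-4-(2-iodoethyl)-2,2,5,5-tetramethyl-1,3-dioxolane | ICC[C@H]1C(C)(C)OC(C)(C)O1 | intermediate
5 | (1S,5S)-4,6,6-trimethylbicyclo[3.1.1]hept-3-en-2-one [(−)-verbenone] | CC1=CC(=O)[C@H]2C[C@@H]1C2(C)C | starting material
6 | {2-[(4S)-2,2,5,5-tetramethyl-1,3-dioxolan-4-yl]ethyl}magnesium iodide (not isolated) | I[Mg]CC[C@H]1C(C)(C)OC(C)(C)O1 | intermediate
7 | iodomagnesium (1S,4R,5R)-4,6,6-trimethyl-4-{2-[(4S)-2,2,5,5-tetramethyl-1,3-dioxolan-4-yl]ethyl}bicyclo[3.1.1]hept-2-en-2-olate (not isolated) | C[C@]1(CC[C@H]3C(C)(C)OC(C)(C)O3)C=C(O[Mg]I)[C@H]2C[C@@H]1C2(C)C | intermediate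
8 | (1S,3R,4R,5R)-4,6,6-trimethyl-3-(prop-2-en-1-yl)-4-{2-[(4S)-2,2,5,5-tetramethyl-1,3-dioxolan-4-yl]ethyl}bicyclo[3.1.1]heptan-2-one | C[C@]1(CC[C@H]3C(C)(C)OC(C)(C)O3)[C@@H](CC=C)C(=O)[C@H]2C[C@@H]1C2(C)C | intermediate
9 | (4R,5R,6R)-5-[(3S)-3,4-bis(acetyloxy)-4-methylpentyl]-5-methyl-4-(prop-1-en-2-yl)-6-(prop-2-en-1-yl)cyclohex-1-en-1-yl acetate | CC(=O)OC1=CC[C@H](C(C)=C)[C@@](C)(CC[C@H](OC(C)=O)C(C)(C)OC(C)=O)[C@H]1CC=C | intermediate
10 | (2S,3R,4R)-3-[(3S)-3,4-dihydroxy-4-methylpentyl]-3-methyl-4-(prop-1-en-2-yl)-2-(prop-2-en-1-yl)cyclohexan-1-one | O=C1CC[C@H](C(C)=C)[C@@](C)(CC[C@H](O)C(C)(C)O)[C@@H]1CC=C | intermediate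
11 | bis(α-methoxy hydroperoxide) of 10: 3-[(3S)-3,4-dihydroxy-4-methylpentyl]-2-(2-hydroperoxy-2-methoxyethyl)-4-(1-hydroperoxy-1-methoxyethyl)-3-methylcyclohexan-1-one, ring and chain centres as in 10, peroxyacetal carbons as mixtures (not isolated) | O=C1CC[C@H](C(C)(OC)OO)[C@@](C)(CC[C@H](O)C(C)(C)O)[C@@H]1CC(OC)OO | intermediate
12 | methyl [(1S,2S,3S)-3-(acetyloxy)-2-[(3S)-3-(acetyloxy)-4-hydroxy-4-methylpentyl]-2-methyl-6-oxocyclohexyl]acetate (not isolated) | O=C1CC[C@H](OC(C)=O)[C@@](C)(CC[C@H](OC(C)=O)C(C)(C)O)[C@@H]1CC(=O)OC | intermediate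
13 | methyl [(1S,2S,3S)-2-[(3S)-3,4-dihydroxy-4-methylpentyl]-3-hydroxy-2-methyl-6-oxocyclohexyl]acetate | O=C1CC[C@H](O)[C@@](C)(CC[C@H](O)C(C)(C)O)[C@@H]1CC(=O)OC | intermediate
14 | methyl [(1S,2S,3S)-3-hydroxy-2-{2-[(4S)-2-methoxy-2,5,5-trimethyl-1,3-dioxolan-4-yl]ethyl}-2-methyl-6-oxocyclohexyl]acetate, orthoester carbon as a mixture (not isolated) | O=C1CC[C@H](O)[C@@](C)(CC[C@H]2C(C)(C)OC(C)(OC)O2)[C@@H]1CC(=O)OC | intermediate
15 | methyl [(3S,5aS,6S,9aS)-3-(acetyloxy)-2,2,5a-trimethyl-7-oxodecahydro-1-benzoxepin-6-yl]acetate | O=C1CC[C@@H]2OC(C)(C)[C@@H](OC(C)=O)CC[C@@]2(C)[C@@H]1CC(=O)OC | intermediate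
16 | [(3S,5aS,6S,9aS)-3-hydroxy-2,2,5a-trimethyl-7-oxodecahydro-1-benzoxepin-6-yl]acetic acid | O=C1CC[C@@H]2OC(C)(C)[C@@H](O)CC[C@@]2(C)[C@@H]1CC(=O)O | intermediate
17 | [(3S,5aS,6R,9aS)-3-hydroxy-2,2,5a-trimethyl-7-methylidenedecahydro-1-benzoxepin-6-yl]acetic acid | C=C1CC[C@@H]2OC(C)(C)[C@@H](O)CC[C@@]2(C)[C@@H]1CC(=O)O | intermediate
18 | tris(bromomagnesium) salt of [(3S,5aS,6S,7R,9aS)-3,7-dihydroxy-2,2,5a,7-tetramethyldecahydro-1-benzoxepin-6-yl]acetic acid (not isolated) | Br[Mg]O[C@]1(C)CC[C@@H]2OC(C)(C)[C@@H](O[Mg]Br)CC[C@@]2(C)[C@@H]1CC(=O)O[Mg]Br | intermediate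
19 | [(3S,5aS,6S,7R,9aS)-3,7-bis(acetyloxy)-2,2,5a,7-tetramethyldecahydro-1-benzoxepin-6-yl]acetic acid | CC(=O)O[C@]1(C)CC[C@@H]2OC(C)(C)[C@@H](OC(C)=O)CC[C@@]2(C)[C@@H]1CC(=O)O | intermediate
20 | (3S,5aS,6R,9aS)-6-{2-[(3S,5aS,6S,7R,9aS)-3,7-bis(acetyloxy)-2,2,5a,7-tetramethyldecahydro-1-benzoxepin-6-yl]ethyl}-2,2,5a-trimethyl-7-methylidenedecahydro-1-benzoxepin-3-ol (CNP0412606.1) | C=C1CC[C@@H]2OC(C)(C)[C@@H](O)CC[C@@]2(C)[C@@H]1CC[C@H]1[C@]2(C)CC[C@H](OC(C)=O)C(C)(C)O[C@H]2CC[C@@]1(C)OC(C)=O | target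

**Totals and risks**

Total step count: 12. Longest linear sequence: 11 steps (1 → 2 → 3 → 4 → 8 → 9 → 10 → 13 → 15 → 16 → 17 or 19 → 20).

The three steps most likely to fail:

Step 8 (the proposed new reaction). The C7 hydroxyl could open the acetoxonium ion at C3 to give a six-membered ether, or the ion could lose a proton instead of closing the seven-membered ring. The fallback uses known chemistry, sets out from 13 and comes back at 16. Triol 13 is taken through the orthoacetate / Me3SiCl / K2CO3–MeOH diol-to-epoxide sequence, which gives net retention at C3 and masks the C7 hydroxyl in situ as its silyl ether, to give methyl [(1S,2S,3S)-2-{2-[(2S)-3,3-dimethyloxiran-2-yl]ethyl}-3-hydroxy-2-methyl-6-oxocyclohexyl]acetate F1. Camphorsulfonic acid in CH2Cl2 at 0 °C then lets the C7 hydroxyl open the trisubstituted epoxide at its tertiary carbon (7-endo hydroxy-epoxide cyclisation) to give methyl [(3S,5aS,6S,9aS)-3-hydroxy-2,2,5a-trimethyl-7-oxodecahydro-1-benzoxepin-6-yl]acetate F2, which is saponified under the step 9 conditions to 16.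

Step 12 (crossed Kolbe). Radical pairing is statistical, so both symmetrical dimers form besides 20, and methoxide formed at the cathode may attack the acetates. The fallback sets out from 17 and 19 and comes back at 20. Each acid is converted with N-hydroxyphthalimide and DIC into its redox-active ester: 17 gives 1,3-dioxoisoindolin-2-yl [(3S,5aS,6R,9aS)-3-hydroxy-2,2,5a-trimethyl-7-methylidenedecahydro-1-benzoxepin-6-yl]acetate F3 and 19 gives 1,3-dioxoisoindolin-2-yl [(3S,5aS,6S,7R,9aS)-3,7-bis(acetyloxy)-2,2,5a,7-tetramethyldecahydro-1-benzoxepin-6-yl]acetate F4. The two esters, the second in threefold excess, are then joined by nickel-catalysed reductive electrolysis (NiCl2·glyme, 2,2′-bipyridine, Mg sacrificial anode, DMF), a known doubly decarboxylative C(sp3)–C(sp3) cross-coupling, to give 20.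

Step 5 (cyclobutane fragmentation). BF3 may ionise the tertiary acetate formed from the acetonide (an acetoxonium ion there would scramble C3) or trigger cation–olefin side reactions. The fallback sets out from 8 and comes back at 10. Aqueous acetic acid removes the acetonide to give (1S,3R,4R,5R)-4-[(3S)-3,4-dihydroxy-4-methylpentyl]-4,6,6-trimethyl-3-(prop-2-en-1-yl)bicyclo[3.1.1]heptan-2-one F5. 1,1′-Carbonyldiimidazole converts the diol into the non-ionisable cyclic carbonate (1S,3R,4R,5R)-4-{2-[(4S)-5,5-dimethyl-2-oxo-1,3-dioxolan-4-yl]ethyl}-4,6,6-trimethyl-3-(prop-2-en-1-yl)bicyclo[3.1.1]heptan-2-one F6. The same BF3·OEt2/Zn(OAc)2/Ac2O fragmentation then gives (4R,5R,6R)-5-{2-[(4S)-5,5-dimethyl-2-oxo-1,3-dioxolan-4-yl]ethyl}-5-methyl-4-(prop-1-en-2-yl)-6-(prop-2-en-1-yl)cyclohex-1-en-1-yl acetate F7, and NaOMe/MeOH under the step 6 conditions cleaves both the enol acetate and the carbonate to 10.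

**Further compounds**
F1 | step 8 | methyl [(1S,2S,3S)-2-{2-[(2S)-3,3-dimethyloxiran-2-yl]ethyl}-3-hydroxy-2-methyl-6-oxocyclohexyl]acetate | O=C1CC[C@H](O)[C@@](C)(CC[C@@H]2OC2(C)C)[C@@H]1CC(=O)OC
F2 | step 8 | methyl [(3S,5aS,6S,9aS)-3-hydroxy-2,2,5a-trimethyl-7-oxodecahydro-1-benzoxepin-6-yl]acetate | O=C1CC[C@@H]2OC(C)(C)[C@@H](O)CC[C@@]2(C)[C@@H]1CC(=O)OC
F3 | step 12 | 1,3-dioxoisoindolin-2-yl [(3S,5aS,6R,9aS)-3-hydroxy-2,2,5a-trimethyl-7-methylidenedecahydro-1-benzoxepin-6-yl]acetate | C=C1CC[C@@H]2OC(C)(C)[C@@H](O)CC[C@@]2(C)[C@@H]1CC(=O)ON3C(=O)c4ccccc4C3=O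
F4 | step 12 | 1,3-dioxoisoindolin-2-yl [(3S,5aS,6S,7R,9aS)-3,7-bis(acetyloxy)-2,2,5a,7-tetramethyldecahydro-1-benzoxepin-6-yl]acetate | CC(=O)O[C@]1(C)CC[C@@H]2OC(C)(C)[C@@H](OC(C)=O)CC[C@@]2(C)[C@@H]1CC(=O)ON3C(=O)c4ccccc4C3=O
F5 | step 5 | (1S,3R,4R,5R)-4-[(3S)-3,4-dihydroxy-4-methylpentyl]-4,6,6-trimethyl-3-(prop-2-en-1-yl)bicyclo[3.1.1]heptan-2-one | C[C@]1(CC[C@H](O)C(C)(C)O)[C@@H](CC=C)C(=O)[C@H]2C[C@@H]1C2(C)C
F6 | step 5 | (1S,3R,4R,5R)-4-{2-[(4S)-5,5-dimethyl-2-oxo-1,3-dioxolan-4-yl]ethyl}-4,6,6-trimethyl-3-(prop-2-en-1-yl)bicyclo[3.1.1]heptan-2-one | C[C@]1(CC[C@H]3C(C)(C)OC(=O)O3)[C@@H](CC=C)C(=O)[C@H]2C[C@@H]1C2(C)C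
F7 | step 5 | (4R,5R,6R)-5-{2-[(4S)-5,5-dimethyl-2-oxo-1,3-dioxolan-4-yl]ethyl}-5-methyl-4-(prop-1-en-2-yl)-6-(prop-2-en-1-yl)cyclohex-1-en-1-yl acetate | CC(=O)OC1=CC[C@H](C(C)=C)[C@@](C)(CC[C@H]2C(C)(C)OC(=O)O2)[C@H]1CC=C
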